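(All runs were computed with made-up constants.)

If every step that makes and consumes the target sped up alike with concentration, doubling the charge at fixed equivalents would shorten the clock without changing the percentages. The flask would then repeat the summer run's highest reading, 7.8%, at 0.167 d. If instead the target's formation sped up while its loss kept its pace, the same percentage would double to 15.6%, at about the summer time of 0.333 d.

- summer: starting material 0.15 M; coupling partner 5 equiv; run made earlier
- flask: starting material 0.30 M; coupling partner 5.00 equiv; time 12 d

- summer (time / d: target / %, starting material / %): 0.208: 6.1, 73.4; 0.333: 7.8, 65.4; 0.625: 4.4, 52.3; 1.25: 2.6, 34.0; 2.50: 0.9, 17.7

(each reading ± 0.5 percentage points)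

- a reading or a percentage of target counts all its forms, free or not

- the best time, 12 d at the latest, for target
- the amount of target, in percent of the starting material charged, at that time

The summer readings carry a mark of each end, so this reckoning places the flask between them. The decay constant of the starting material, the limiting reagent, as read from the summer run, falls from 1.49 /d early to 0.522 /d late, so concentration appears to quicken the clock. The ratio of target to starting material is also higher at 0.333 d, 0.119, than at 2.50 d, 0.0508, so concentration appears to favour formation. The two ends are joined at their geometric middle by the rise factor, the square root of the ratio of concentrations at fixed equivalents 1.41. Multiplying the peak reading and dividing its time by this factor gives 11.0% at 0.236 d.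

The forecast, on its own grounds that “formation is higher order than its decay”, gives 11% (range 7% to 17%) at 0.25 d (range 0.12 d to 0.6 d).

The flask gives 11.9% at 0.228 d.

    starting material + coupling partner ⇌ target (K = 0.140 /M, k = 0.00100 /M/min)
    starting material + 2 coupling partner → side product (k = 0.00150 /M²/min)
    crystals ⇌ target, rate k3*(cs3 - [target]) while solid is left; crystals form when [target] > cs3 (solubility = 18.0 mM, k = 0.0660 /min)
    target ⇌ isomer of the product (K = 1.50, k = 5.80 × 10⁻⁵ /min)

In the flask at 0.228 d, 5.85% of the starting material charged stands as crystals, counted within the target. The summer reading times the rise factor lies 0.84 percentage points below the flask. For the neighbouring flask at 0.075 M, half the summer concentration at the same equivalents, the summer reading divided by the rise factor gives 5.53%, and the best amount of target in that flask is 4.34%.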